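J is the product wanted, and L goes on to consume it.

    Z + L → E + Q (k1 = 0.0012 /M/s, Ea1 = 78.0 kJ/mol)
    E → J (k2 = 5.1 × 10⁻⁵ /s, Ea2 = 90.0 kJ/mol)
    L + J → L.J (k3 = 6.8 × 10⁻⁵ /M/s, Ea3 = 64.0 kJ/mol)
    E → G (k4 = 4.8 × 10⁻⁵ /s, Ea4 = 85.0 kJ/mol)
    (constants at 25 °C)

all flasks: Z 0.80 M; L 1.80 equiv; time 12 h

| run | temperature |
|---|---|
| delta | 50 °C |
| eta | 25 °C |

1. the flask with the highest amount of J, in percent of the Z charged ("all alike" if they lie within 1.5 percentage points) (delta / eta / all alike)
2. final J, as a percentage of the Z charged, in delta
3. final J, as a percentage of the Z charged, in eta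

- the list of constants is for 25 °C, to be carried to other temperatures by the activation energies

Start with eta. Z is the limiting reagent, and the excess of L over it is 0.640 M. Z becomes E within about 0.362 h, and E lives a time τE = 2.81 h, so treat E as charged at the start. A share s = 51.5 % of E goes towards J.

Now hold c_L constant, which makes the loss of J pseudo-first-order, and call one over k3 times c_L the J lifetime τJ. At the excess it is 6.38 h. Two consecutive first-order steps then give J = s·τJ/(τJ−τE)·(e^(−t/τJ) − e^(−t/τE)).

Since c_L sinks below the excess as L.J forms, this lifetime is too short and gives a bound from below: 12.7 % at 12 h. For a bound from above, let the whole J branch end as L.J. That leaves 0.228 M of L and a ceiling of 30.4 %. Tighten it: the lower bound's own L.J is the most to expect, so c_L should stay above 0.336 M. The lifetime is then at most 12.2 h and the ceiling falls to 24.0 %.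

For delta, step 3 speeds up 7.4-fold and step 2 17-fold, and step 4 by 14.2 from its activation energy. The share becomes 55.4 %, and the crude ceiling gives 0.835 %. That is below eta's floor, so expect more J in eta.

The forecast says eta, with 0.3 % in delta and 18 % in eta, because “J is steadily consumed by the leftover L”. Its eta value lies between eta's two bounds, and its delta value lies under delta's ceiling.

The simulation gives eta, with 0.263 % in delta and 18.3 % in eta. Eta ends with L at 26.5 % of its charge, so the J lifetime there reads 10.7 h, shorter than the limit 12.2 h. Now take eta with 0.48 M of Z at the same equivalents of L. The excess shrinks with Z, so the J lifetime stretches to 10.6 h, and the same formula gives a floor of 21.7 %. The tightened ceiling, from 0.244 M of L, is 29.3 %. That flask gives 25.9 % of J.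

All constants come from no measurement; what happens was integrated by code.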